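Numbering used (daucane): C1 = ring-fusion C(CH3), C4 = C(OH)(i-Pr), C5 = ring-fusion CH, C6 = CH–O(acyl), C8 = C(CH3)=, C9 = CH=, C10 = C=O; C2, C3, C7 = CH2.
Cuts, in retrosynthetic order: C6–O (ester); C8=C9 (seven-membered ring, metathesis); C1–C5 (five-membered ring, enolate + epoxide); C3–C4 (B-alkyl coupling); C6–C7 (methallylation); C5–C6 (formylation).
Forward: one acyclic chain is built from 3-methylbut-1-yne, a methallylstannane, racemic 2-methylbut-3-enoic acid and a propenyl Grignard reagent; the five-membered ring closes first, the seven-membered ring second, the veratrate goes on last.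
Enabling feature: within the five-membered ring, C10(=O)–C1–C5–C4–OH is a γ-hydroxy ketone; C1 is the only α′ C–H of the enone and C5 is the neighbour of the tertiary carbinol C4, so C1–C5 is the retron of a C1 enolate opening a C4–C5 epoxide at C5.
Stereochemistry: C6 by catalyst control (methallylation); the C4–C5 epoxide by C6–OH-directed epoxidation; C5 by inversion and C4 by retention in the ring closure; C1 is carried as both epimers and is set only when their common enolate closes the ring (stereoconvergent).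

Key step: step 9

Remark: prop-1-en-1-ylmagnesium bromide is an E/Z mixture; compounds 14–18 are drawn as E enones, and the geometry is without consequence because this terminus leaves as propene in step 10.

Step 1
Reactants: 1 3-methylbut-1-yne
Product: 3 4-methylpent-2-ynal, via lithium acetylide 2 (not isolated)
Conditions: n-BuLi, THF, −78 °C; DMF, −78 → 0 °C; inverse quench into aq. KH2PO4
Reagents that add atoms: N,N-dimethylformamide, CN(C)C=O
Why: Lithiation of the terminal alkyne and formylation of the acetylide with DMF, with a phosphate-buffered inverse quench that should keep the liberated amine from adding to the ynal; no stereocentre is formed.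

Step 2
Reactants: 3 4-methylpent-2-ynal; 4 tributyl(2-methylprop-2-en-1-yl)stannane
Product: 5 (4S)-2,7-dimethyloct-1-en-5-yn-4-ol
Conditions: (S)-BINOL (10 mol %), Ti(OiPr)4 (10 mol %), 4 Å molecular sieves, CH2Cl2, −20 °C; aq. NaHCO3
Reagents that add atoms: none
Why: Keck asymmetric methallylation, in which the BINOL–Ti(OiPr)4 Lewis acid binds the ynal and exposes one face to the stannane, so that C6 is set by catalyst control; (S)-BINOL should give the (S) carbinol, as it does with other aldehydes whose substituent outranks the allyl group.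

Step 3
Reactants: 5 (4S)-2,7-dimethyloct-1-en-5-yn-4-ol
Product: 7 (4S,5Z)-6-iodo-2,7-dimethylocta-1,5-dien-4-ol, via alkenylaluminate 6 (not isolated)
Conditions: NaAlH2(OCH2CH2OMe)2 (Red-Al), THF, 0 °C → rt; I2, −78 → 0 °C; aq. Na2S2O3, potassium sodium tartrate
Reagents that add atoms: iodine, II
Why: Hydroxyl-directed trans-hydroalumination delivers hydride to C5 and holds aluminium on C4 in a five-membered alkoxyaluminate, and iodinolysis with retention should give the Z iodide with the isopropyl group trans to C6, which fixes the alkene geometry.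

Step 4
Reactants: 8 2-methylbut-3-enoic acid (racemic)
Product: 10 N-methoxy-N,2-dimethylbut-3-enamide (racemic), via acylimidazole 9 (not isolated)
Conditions: CDI, CH2Cl2, 0 °C; MeNH(OMe)·HCl, rt
Reagents that add atoms: N,O-dimethylhydroxylamine hydrochloride, CNOC.Cl
Why: Acylimidazole activation followed by Weinreb amide formation under near-neutral conditions that should leave the β,γ-alkene out of conjugation; the α-centre (future C1) is deliberately racemic.

Step 5
Reactants: 10 N-methoxy-N,2-dimethylbut-3-enamide; 7 (4S,5Z)-6-iodo-2,7-dimethylocta-1,5-dien-4-ol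
Product: 12 (5E,7S)-7-hydroxy-N-methoxy-N,2,9-trimethyl-5-(propan-2-yl)deca-5,9-dienamide (both C-2 epimers), via alkylborane 11 (not isolated)
Conditions: 9-BBN, THF, 0 °C → rt (on 10); then 7, Pd(dppf)Cl2 (5 mol %), AsPh3, Cs2CO3, DMF/H2O, rt
Reagents that add atoms: none
Why: Anti-Markovnikov hydroboration with 9-BBN and B-alkyl Suzuki–Miyaura coupling, which joins C3 to C4 with retention of alkene geometry, so that C3 ends cis to C6, and which tolerates the free alcohol and the amide.

Step 6
Reactants: 12 (5E,7S)-7-hydroxy-N-methoxy-N,2,9-trimethyl-5-(propan-2-yl)deca-5,9-dienamide; 13 prop-1-en-1-ylmagnesium bromide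
Product: 14 (2E,8E,10S)-10-hydroxy-5,12-dimethyl-8-(propan-2-yl)trideca-2,8,12-trien-4-one (both C-5 epimers)
Conditions: 13 (2.5 equiv), THF, −20 → 0 °C; cold aq. NH4Cl
Reagents that add atoms: none
Why: Weinreb ketone synthesis, in which the chelated tetrahedral intermediate should stop at the ketone stage after one equivalent of the Grignard reagent has been consumed by the hydroxyl group.

Step 7
Reactants: 14 (2E,8E,10S)-10-hydroxy-5,12-dimethyl-8-(propan-2-yl)trideca-2,8,12-trien-4-one
Product: 15 (2E)-7-{(2R,3R)-3-[(1S)-1-hydroxy-3-methylbut-3-en-1-yl]-2-(propan-2-yl)oxiran-2-yl}-5-methylhept-2-en-4-one (both C-5 epimers)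
Conditions: mCPBA (1.05 equiv), NaHCO3, CH2Cl2, −20 → 0 °C
Reagents that add atoms: 3-chloroperoxybenzoic acid (mCPBA), O=C(OO)c1cccc(Cl)c1
Why: Hydroxyl-directed (Henbest) peracid epoxidation, in which A(1,3) strain between C3 and the C6 substituents keeps C6–H in the alkene plane so that the hydrogen-bonded peracid attacks the face syn to the hydroxyl group and should give the threo (4R,5R) epoxide, while the enone and the 1,1-disubstituted alkene react more slowly.

Step 8
Reactants: 15 (2E)-7-{(2R,3R)-3-[(1S)-1-hydroxy-3-methylbut-3-en-1-yl]-2-(propan-2-yl)oxiran-2-yl}-5-methylhept-2-en-4-one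
Product: 16 (2E)-7-{(2R,3R)-3-[(1S)-1-{[tert-butyl(dimethyl)silyl]oxy}-3-methylbut-3-en-1-yl]-2-(propan-2-yl)oxiran-2-yl}-5-methylhept-2-en-4-one (both C-5 epimers)
Conditions: TBSCl, imidazole, DMF, rt
Reagents that add atoms: tert-butyldimethylsilyl chloride, CC(C)(C)[Si](C)(C)Cl
Why: Silylation of the secondary alcohol under neutral conditions, which removes the alkoxide that would otherwise trigger Payne rearrangement of the epoxide in step 9.

Step 9
Reactants: 16 (2E)-7-{(2R,3R)-3-[(1S)-1-{[tert-butyl(dimethyl)silyl]oxy}-3-methylbut-3-en-1-yl]-2-(propan-2-yl)oxiran-2-yl}-5-methylhept-2-en-4-one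
Product: 18 (2E)-1-{(1S,2S,3R)-2-[(1S)-1-{[tert-butyl(dimethyl)silyl]oxy}-3-methylbut-3-en-1-yl]-3-hydroxy-1-methyl-3-(propan-2-yl)cyclopentyl}but-2-en-1-one, via potassium enolate 17 (not isolated)
Conditions: KN(SiMe3)2 (1.05 equiv), THF, 0.02 M, −78 °C → rt; aq. NH4Cl
Reagents that add atoms: none
Why: KN(SiMe3)2 removes the single α′ proton at C1, so both C1 epimers of 16 merge in one planar cross-conjugated enolate 17, whose α carbon attacks the epoxide at C5 anti to the C5–O bond (intramolecular SN2) and releases the C4 alkoxide. The closest known reaction type is the Stork epoxynitrile cyclization, extended here from a nitrile anion to a ketone enolate. The five-membered ring (C1–C2–C3–C4–C5) closes in the 5-endo-tet mode, because the 4-exo alternative would require substitution at the fully substituted C4, and the γ-dienolate could only form seven- or nine-membered rings and should revert by proton exchange. C5 is set by inversion at the epoxide carbon and C4 keeps the configuration fixed in step 7, so the relay from C6 to C4 and C5 is stereospecific. C1 is set in the ring-closing transition state, where the bulky potassium enolate branch (C10) should take the position anti to the C6 side chain on C5 and leave the methyl group syn, which gives the trans relation of C10 and C6 needed for the trans-fused bicycle. The step needs C- over O-alkylation, attack at C5 and not at C4, and facial control at C1; the tether length, the substitution pattern of the epoxide, the silyl ether and the non-chelating potassium counter-ion should secure them.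

Step 10
Reactants: 18 (2E)-1-{(1S,2S,3R)-2-[(1S)-1-{[tert-butyl(dimethyl)silyl]oxy}-3-methylbut-3-en-1-yl]-3-hydroxy-1-methyl-3-(propan-2-yl)cyclopentyl}but-2-en-1-one
Product: 19 (3R,3aS,4S,8aS)-4-{[tert-butyl(dimethyl)silyl]oxy}-3-hydroxy-6,8a-dimethyl-3-(propan-2-yl)-2,3,3a,4,5,8a-hexahydroazulen-8(1H)-one
Conditions: second-generation Grubbs catalyst (H2IMes)(PCy3)Cl2Ru=CHPh (10 mol %), toluene (5 mM), 80 °C
Reagents that add atoms: none
Why: Ring-closing metathesis of the enone olefin with the 1,1-disubstituted alkene should give the trisubstituted C8=C9 bond of the cycloheptenone with loss of propene, the trans-1,2 disposition of the two chains on the cyclopentane defining the trans ring fusion; no new stereocentre is formed.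

Step 11
Reactants: 19 (3R,3aS,4S,8aS)-4-{[tert-butyl(dimethyl)silyl]oxy}-3-hydroxy-6,8a-dimethyl-3-(propan-2-yl)-2,3,3a,4,5,8a-hexahydroazulen-8(1H)-one
Product: 20 (3R,3aS,4S,8aS)-3,4-dihydroxy-6,8a-dimethyl-3-(propan-2-yl)-2,3,3a,4,5,8a-hexahydroazulen-8(1H)-one
Conditions: HF·pyridine, THF/pyridine, 0 °C → rt
Reagents that add atoms: none
Why: Fluoride-induced cleavage of the silyl ether under weakly acidic conditions, chosen because the δ-oxygenated enone is sensitive to base (γ-deprotonation and elimination).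

Step 12
Reactants: 20 (3R,3aS,4S,8aS)-3,4-dihydroxy-6,8a-dimethyl-3-(propan-2-yl)-2,3,3a,4,5,8a-hexahydroazulen-8(1H)-one; 21 3,4-dimethoxybenzoyl chloride
Product: 22 (3R,3aS,4S,8aS)-3-hydroxy-6,8a-dimethyl-8-oxo-3-(propan-2-yl)-1,2,3,3a,4,5,8,8a-octahydroazulen-4-yl 3,4-dimethoxybenzoate
Conditions: Et3N, DMAP (cat.), CH2Cl2, 0 °C → rt
Reagents that add atoms: none
Why: DMAP-catalysed acylation (nucleophilic catalysis) that should esterify the secondary C6 hydroxyl with retention while the hindered tertiary C4 hydroxyl stays free.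

Compound list
1 | 3-methylbut-1-yne | CC(C)C#C | starting material
2 | lithium 3-methylbut-1-yn-1-ide | CC(C)C#C[Li] | intermediate (not isolated)
3 | 4-methylpent-2-ynal | CC(C)C#CC=O | intermediate
4 | tributyl(2-methylprop-2-en-1-yl)stannane | CC(=C)C[Sn](CCCC)(CCCC)CCCC | starting material
5 | (4S)-2,7-dimethyloct-1-en-5-yn-4-ol | CC(C)C#C[C@H](CC(C)=C)O | intermediate
6 | sodium alkenylaluminate: five-membered 1,2-oxaaluminate formed from 5, Al on C4 with two 2-methoxyethoxy ligands, (S) at the carbinol carbon | [Na+].CC(C)C1=C[C@H](CC(C)=C)O[Al-]1(OCCOC)OCCOC | intermediate (not isolated)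
7 | (4S,5Z)-6-iodo-2,7-dimethylocta-1,5-dien-4-ol | CC(C)/C(I)=C/[C@H](CC(C)=C)O | intermediate
8 | 2-methylbut-3-enoic acid (racemic) | C=CC(C)C(=O)O | starting material
9 | 1-(1H-imidazol-1-yl)-2-methylbut-3-en-1-one (racemic) | C=CC(C)C(=O)n1ccnc1 | intermediate (not isolated)
10 | N-methoxy-N,2-dimethylbut-3-enamide (racemic) | C=CC(C)C(=O)N(C)OC | intermediate
11 | 4-(9-borabicyclo[3.3.1]nonan-9-yl)-N-methoxy-N,2-dimethylbutanamide (racemic) | CON(C)C(=O)C(C)CCB1C2CCCC1CCC2 | intermediate (not isolated)
12 | (5E,7S)-7-hydroxy-N-methoxy-N,2,9-trimethyl-5-(propan-2-yl)deca-5,9-dienamide (both C-2 epimers) | CON(C)C(=O)C(C)CC/C(C(C)C)=C\[C@H](CC(C)=C)O | intermediate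
13 | prop-1-en-1-ylmagnesium bromide (E/Z mixture) | CC=C[Mg]Br | starting material
14 | (2E,8E,10S)-10-hydroxy-5,12-dimethyl-8-(propan-2-yl)trideca-2,8,12-trien-4-one (both C-5 epimers) | C/C=C/C(=O)C(C)CC/C(C(C)C)=C\[C@H](CC(C)=C)O | intermediate
15 | (2E)-7-{(2R,3R)-3-[(1S)-1-hydroxy-3-methylbut-3-en-1-yl]-2-(propan-2-yl)oxiran-2-yl}-5-methylhept-2-en-4-one (both C-5 epimers) | C/C=C/C(=O)C(C)CC[C@]1(C(C)C)O[C@@H]1[C@H](CC(C)=C)O | intermediate
16 | (2E)-7-{(2R,3R)-3-[(1S)-1-{[tert-butyl(dimethyl)silyl]oxy}-3-methylbut-3-en-1-yl]-2-(propan-2-yl)oxiran-2-yl}-5-methylhept-2-en-4-one (both C-5 epimers) | C/C=C/C(=O)C(C)CC[C@]1(C(C)C)O[C@@H]1[C@H](CC(C)=C)O[Si](C)(C)C(C)(C)C | intermediate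
17 | potassium enolate of 16 (cross-conjugated, C1=C10 enolate) | [K+].C/C=C/C([O-])=C(C)CC[C@]1(C(C)C)O[C@@H]1[C@H](CC(C)=C)O[Si](C)(C)C(C)(C)C | intermediate (not isolated)
18 | (2E)-1-{(1S,2S,3R)-2-[(1S)-1-{[tert-butyl(dimethyl)silyl]oxy}-3-methylbut-3-en-1-yl]-3-hydroxy-1-methyl-3-(propan-2-yl)cyclopentyl}but-2-en-1-one | C/C=C/C(=O)[C@@]1(C)CC[C@@](O)(C(C)C)[C@@H]1[C@H](CC(C)=C)O[Si](C)(C)C(C)(C)C | intermediate
19 | (3R,3aS,4S,8aS)-4-{[tert-butyl(dimethyl)silyl]oxy}-3-hydroxy-6,8a-dimethyl-3-(propan-2-yl)-2,3,3a,4,5,8a-hexahydroazulen-8(1H)-one | CC(C)(C)[Si](C)(C)O[C@H]1CC(C)=CC(=O)[C@@]2(C)CC[C@@](O)(C(C)C)[C@H]12 | intermediate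
20 | (3R,3aS,4S,8aS)-3,4-dihydroxy-6,8a-dimethyl-3-(propan-2-yl)-2,3,3a,4,5,8a-hexahydroazulen-8(1H)-one | O[C@H]1CC(C)=CC(=O)[C@@]2(C)CC[C@@](O)(C(C)C)[C@H]12 | intermediate
21 | 3,4-dimethoxybenzoyl chloride | COc1ccc(C(Cl)=O)cc1OC | starting material
22 | (3R,3aS,4S,8aS)-3-hydroxy-6,8a-dimethyl-8-oxo-3-(propan-2-yl)-1,2,3,3a,4,5,8,8a-octahydroazulen-4-yl 3,4-dimethoxybenzoate | COc1ccc(C(=O)O[C@H]2CC(C)=CC(=O)[C@@]3(C)CC[C@@](O)(C(C)C)[C@H]23)cc1OC | target

Total steps: 12. Longest linear sequence: 11 steps (steps 1–3 and 5–12, from 3-methylbut-1-yne); step 4 prepares the side fragment.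

Steps most likely to fail

Step 9. The endo ring closure at the hindered C5 may be slower than enolate equilibration and intermolecular Michael addition to the enone, or facial control at C1 may be incomplete. The fallback sets out from 8 and 7 and comes back at 18; it moves the ring closure to an ester enolate and builds the enone afterwards. Acid 8 is esterified (MeI, K2CO3, DMF) to methyl 2-methylbut-3-enoate F1, which is hydroborated with 9-BBN to the alkylborane F2 and coupled with 7 as in step 5 to the hydroxy ester F3. mCPBA as in step 7 should give the epoxy alcohol F4, and TBSCl/imidazole the silyl ether F5. LiN(iPr)2 in THF/DMPU (−78 → 0 °C) generates the lithium ester enolate F6, a stronger nucleophile with one acidic site and no Michael acceptor, which should close the same C1–C5 bond to the cyclopentane ester F7. MeNH(OMe)·HCl/i-PrMgCl converts F7 into the Weinreb amide F8, and 13 then gives 18.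

Step 10. Metathesis between the electron-poor internal enone olefin and the 1,1-disubstituted alkene may be slow while a trans-fused seven-membered ring has to form, so that oligomerisation or catalyst decomposition competes. The fallback sets out from 18 and comes back at 19; it closes the ring at the allylic-alcohol oxidation level. Luche reduction (NaBH4, CeCl3·7H2O, MeOH, −78 °C) gives the dienol F9 (both C10 epimers). Ring-closing metathesis with the second-generation Hoveyda–Grubbs catalyst (H2IMes)Cl2Ru=CH(2-iPrO-C6H4) should give the cycloheptenol F10, and MnO2 reoxidises the allylic alcohol to 19.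

Step 7. Facial selectivity of the directed epoxidation may be incomplete, or the 1,1-disubstituted alkene may be epoxidised as well. The fallback sets out from 14 and comes back at 16; it replaces substrate direction by reagent control. TBSCl/imidazole gives the silyl ether F11. Shi epoxidation (D-fructose-derived ketone, KHSO5, K2CO3, MeCN/dimethoxymethane/H2O, 0 °C) should then deliver the (R,R)-type epoxide expected from the spiro transition-state model for (E)-trisubstituted alkenes, that is 16 directly; the enantiomeric ketone serves if the sense is opposite.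

Further compounds
F1 | step 9 | methyl 2-methylbut-3-enoate (racemic) | C=CC(C)C(=O)OC
F2 | step 9 | methyl 4-(9-borabicyclo[3.3.1]nonan-9-yl)-2-methylbutanoate (racemic) | COC(=O)C(C)CCB1C2CCCC1CCC2
F3 | step 9 | methyl (5E,7S)-7-hydroxy-2,9-dimethyl-5-(propan-2-yl)deca-5,9-dienoate (both C-2 epimers) | COC(=O)C(C)CC/C(C(C)C)=C\[C@H](CC(C)=C)O
F4 | step 9 | methyl 4-{(2R,3R)-3-[(1S)-1-hydroxy-3-methylbut-3-en-1-yl]-2-(propan-2-yl)oxiran-2-yl}-2-methylbutanoate (both C-2 epimers) | COC(=O)C(C)CC[C@]1(C(C)C)O[C@@H]1[C@H](CC(C)=C)O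
F5 | step 9 | tert-butyldimethylsilyl ether of F4 | COC(=O)C(C)CC[C@]1(C(C)C)O[C@@H]1[C@H](CC(C)=C)O[Si](C)(C)C(C)(C)C
F6 | step 9 | lithium ester enolate of F5 | [Li+].COC([O-])=C(C)CC[C@]1(C(C)C)O[C@@H]1[C@H](CC(C)=C)O[Si](C)(C)C(C)(C)C
F7 | step 9 | methyl (1S,2S,3R)-2-[(1S)-1-{[tert-butyl(dimethyl)silyl]oxy}-3-methylbut-3-en-1-yl]-3-hydroxy-1-methyl-3-(propan-2-yl)cyclopentane-1-carboxylate | COC(=O)[C@@]1(C)CC[C@@](O)(C(C)C)[C@@H]1[C@H](CC(C)=C)O[Si](C)(C)C(C)(C)C
F8 | step 9 | (1S,2S,3R)-2-[(1S)-1-{[tert-butyl(dimethyl)silyl]oxy}-3-methylbut-3-en-1-yl]-3-hydroxy-N-methoxy-N,1-dimethyl-3-(propan-2-yl)cyclopentane-1-carboxamide | CON(C)C(=O)[C@@]1(C)CC[C@@](O)(C(C)C)[C@@H]1[C@H](CC(C)=C)O[Si](C)(C)C(C)(C)C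
F9 | step 10 | (2E)-1-{(1S,2S,3R)-2-[(1S)-1-{[tert-butyl(dimethyl)silyl]oxy}-3-methylbut-3-en-1-yl]-3-hydroxy-1-methyl-3-(propan-2-yl)cyclopentyl}but-2-en-1-ol (both carbinol epimers) | C/C=C/C(O)[C@@]1(C)CC[C@@](O)(C(C)C)[C@@H]1[C@H](CC(C)=C)O[Si](C)(C)C(C)(C)C
F10 | step 10 | (3R,3aS,4S,8aS)-4-{[tert-butyl(dimethyl)silyl]oxy}-6,8a-dimethyl-3-(propan-2-yl)-1,2,3,3a,4,5,8,8a-octahydroazulene-3,8-diol (both C-8 epimers) | CC(C)(C)[Si](C)(C)O[C@H]1CC(C)=CC(O)[C@@]2(C)CC[C@@](O)(C(C)C)[C@H]12
F11 | step 7 | (2E,8E,10S)-10-{[tert-butyl(dimethyl)silyl]oxy}-5,12-dimethyl-8-(propan-2-yl)trideca-2,8,12-trien-4-one (both C-5 epimers) | C/C=C/C(=O)C(C)CC/C(C(C)C)=C\[C@H](CC(C)=C)O[Si](C)(C)C(C)(C)C
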